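## Structural features

The target is a cyclohept-2-en-1-one; with the ring numbered from the ketone (C1), the C2=C3 alkene carries a hydroxymethyl group on C2, C4 is a methylene, and C5, C6 and C7 are three contiguous stereocentres. C5 is quaternary (methyl plus a 3-hydroperoxy-4-methylpent-4-enyl chain), C6 bears an (E)-2-(3-methylbut-2-enoyloxy)ethenyl arm cis to the C5 methyl, and C7 bears a 2-oxopropyl group trans to the C6 arm. A fourth stereocentre, the (S)-configured carbinol carbon of the secondary allylic hydroperoxide, lies three bonds from C5 and cannot be controlled from the ring. The fragile groups are the O–O bond (phosphines, low-valent metals, and its own anion, which would attack the enone and the enol ester), the enol ester (acyl transfer), the 2-(hydroxymethyl)enone, the epimerisable C7 and the 1,4-related C1 and side-chain ketones. A hidden hazard is that the aldehyde from which the enol ester must be made stands 1,6 to the methyl ketone, so the two cannot be free together under base. The real difficulty is the quaternary–tertiary–tertiary array on a medium ring, combined with an order of events that brings in the hydroperoxide last and with defined configuration. The key step exploits the fact that C2 is a single carbon between C1 and C3: without it, C1, C3, C4, C5, C6 and C7 form a cyclohexene in which C5/C6 is the stereodiad of a Diels–Alder reaction of an (E)-2-methyl enal, oxygen at C1 lies para to C5, and the C1=C3 enol ether left by that cycloaddition is exactly the bond into which C2 is inserted.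

## Logic of the disconnections

37 ⇒ 36. The Si–O bond on the C2 hydroxymethyl group is cut. The primary alcohol must be masked while the chain carbinol is activated, and its release needs neither base nor reductant, so it is placed last. The forward step must leave the O–O bond, the enol ester and the enone alone.

36 ⇒ 32 + 33 + 34 (through 35). The C–O bond between the chain carbinol carbon and the peroxide oxygen is cut. The peroxide is the most fragile group and is therefore the last heteroatom introduced; the cut turns it into a secondary allylic alcohol of opposite configuration. The forward step must substitute with inversion, without allylic transposition and without forming a peroxide anion.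

32 ⇒ 30 + 31. The C–C bond between the carbinol carbon and the isopropenyl carbon is cut. This removes the remote stereocentre and three carbons and leaves an aldehyde, the one carbonyl that an alkenylchromium reagent attacks beside two ketones. The forward step must take its face selectivity from a ligand alone.

30 ⇒ 28 (through 29). Two carbonyl groups are traced to latent forms: the C7 2-oxopropyl group to an allyl group and the chain aldehyde to a cyclic acetal. Both stay hidden until the arm aldehyde has been consumed, because a free methyl ketone beside the enolising arm aldehyde would close a five-membered aldol ring. The forward step must oxidise the monosubstituted alkene only and hydrolyse the acetal without touching the enol ester.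

28 ⇒ 25 + 27. The acyl–oxygen bond of the enol ester is cut. The enol ester cannot survive amide bases or hydrides and is therefore made after all such steps. The forward step must acylate the aldehyde enol on oxygen with E geometry and leave the ring ketone unenolised.

27 ⇒ 26. The anhydride C–O bond is cut, leading to two molecules of the commercial acid. The anhydride is chosen over the acid chloride, which forms a vinylketene with amines and gives deconjugated esters.

25 ⇒ 24. The arm aldehyde is traced to the primary alcohol. The aldehyde is too reactive to carry and is made immediately before use; the oxidant must not touch the allyl group or the acetal.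

24 ⇒ 23. The benzylic C–O bond of the arm ether is restored. The ether has carried the arm oxygen from the first step; its oxidative removal must spare the terminal alkene, the acetal and the silyl ether.

23 ⇒ 20 + 21 (through 22). The C7–CH2 bond is cut. C7 is the only α-carbon of the ketone that bears hydrogen, and an allyl group is a robust, non-enolisable stand-in for the 2-oxopropyl group. The forward step must deprotonate kinetically at C7 rather than at C4, alkylate once, and place the new group trans to the C6 arm.

20 ⇒ 18 + 19. The Si–O bond is cut. The silyl group chosen must survive amide base, oxidants, dilute acid and chromium reagents and still fall to fluoride at the end.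

18 ⇒ 16 + 17. The C2–CH2 bond is cut, exchanging the hydroxymethyl group for bromine. The halogen is exactly what the ring expansion delivers at C2. The forward step is an sp2–sp3 cross-coupling that must tolerate the enolisable ketone.

16 ⇒ 13 + 14 (through 15). The C1–C2 and C2–C3 bonds are cut and C2 leaves as a one-carbon unit, contracting the seven-membered ring to a cyclohexenyl silyl ether. This is the largest simplification of the plan, since the six-membered ring is a Diels–Alder product. The chain on C5 is carried as a cyclic acetal and not as an ester: an acetal is indifferent to tert-butoxide and to the trihalomethyl anion, and it is later opened by dilute acid, whereas an ester would need a hydride reduction that the C1 ketone could not survive. The forward step must add the carbene to the enol ether only.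

13 ⇒ 12. Two C–H bonds of the chain are removed to give the alkene. The forward hydrogenation must reduce the disubstituted alkene and leave the trisubstituted enol ether and the benzylic ether.

12 ⇒ 10 + 11. The chain C=C bond is cut. Two carbons arrive already at the aldehyde oxidation level and already masked; the hindered, non-enolisable aldehyde must accept a non-stabilised ylide.

10 ⇒ 6 + 9. The C4–C5 and C6–C7 bonds are cut in a retro-Diels–Alder sense. Both ring stereocentres, the quaternary carbon and the regiodefined enol ether come from one step; the alkene geometry of the dienophile fixes their relative configuration. The forward step needs a chiral Lewis acid for the absolute configuration and para regiochemistry from the 2-silyloxy diene.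

9 ⇒ 7 + 8. The Si–O bond of the diene is cut. A bulky silyl group is needed so that the enol ether survives three further steps.

6 ⇒ 4 + 5. The C=C bond of the enal is cut. A stabilised ylide gives the (E)-isomer on which the C5/C6 relationship depends.

4 ⇒ 3. The aldehyde is traced to the alcohol; the oxidation must not trigger β-elimination of the ether.

3 ⇒ 1 + 2. The benzylic C–O bond is cut, leading to the symmetrical diol; monoalkylation is secured by an excess of 1.

## Other disconnections considered

Alternative 1: The C6–CH2 and C7–CH2 bonds are cut together, so that both side arms come from a Diels–Alder reaction in which the C6=C7 alkene of the enone A2 is the dienophile and the silyloxy diene A3 the partner, under a chiral oxazaborolidinium Lewis acid; the cyclohexene of the cis-fused adduct A1 is sacrificed later by cleaving its enol ether into a methyl ketone (C7 side) and a carboxyl group (C6 side).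
- In its favour: both arms arrive in one step on a ready-made seven-membered ring, the cleavage differentiates them at nearly the right oxidation levels, and no C7 alkylation or alkene oxidation is needed. On economy for the C6/C7 substituents it is the better plan.
- Against it: the C5/C6 relationship depends on the diene distinguishing methyl from allyl on the neighbouring quaternary carbon, a weak bias. The β-carbon of A2 is neopentyl, so the dienophile is poor. The catalyst has to cooperate with the stereocentre already present in A2, which itself needs an asymmetric synthesis. The cis ring fusion gives the wrong C7 configuration (correctable by enolisation, so equal in the end). The C2=C3 alkene and the hydroxymethyl group still have to be introduced, and the allyl terminus competes in the oxidative ring cleavage.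
- Comparison: the chosen plan derives C5/C6 from alkene geometry in a suprafacial cycloaddition and is the more reliable on structure; mechanistically both rest on the same class of catalyst.

Alternative 2: The C1–C2 bond is cut in a precursor in which a 2-methylfuran masks both the C1 ketone and the side-chain ketone; zerovalent palladium inserts into a (Z)-vinyl iodide and alkenylates the free α-position of the furan, closing the seven-membered ring as A4.
- In its favour: the 1,4-diketone is hidden in one robust aromatic unit that tolerates bases and nucleophiles, and the C2=C3 alkene with its oxygenated carbon is installed with fixed geometry. The closure is mechanistically sound (oxidative addition, palladation of the electron-rich α-carbon, reductive elimination). No C7 alkylation and no alkene oxidation are required, an advantage over the chosen plan.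
- Against it: the C5/C6 stereodiad has to be built in an open chain before the closure, so the hard problem is moved and not solved. Unmasking a 2-alkenylfuran to a saturated 1,4-diketone needs strong aqueous acid, or an oxidative opening followed by selective reduction, in the presence of an acetal and an allylic silyl ether. C7 is set only on protonation. The prenyl-type chain of A4 still needs an oxygenation that gives no control of the carbinol configuration.
- Comparison: the masked diketone is more robust than the latent groups of the chosen plan, but the step count to the cyclisation substrate and the risk of the unmasking weigh against it.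

Alternative 3: The C1–C2 and C4–C5 bonds are cut; the rhodium vinylcarbenoid from the diazo ester A7 and a chiral dirhodium tetraprolinate, Rh2(DOSP)4, cyclopropanates the terminal alkene of the (E)-triene A6, and the cis-divinylcyclopropane undergoes a Cope rearrangement in situ to the cycloheptadiene A5.
- In its favour: one catalytic asymmetric step forms the ring, the C2 carbon substituent (as an ester), the C2=C3 alkene and the quaternary C5. The Cope step is stereospecific, so the (E)-geometry of A6 and the catalyst together fix C5. For construction of a C2-functionalised seven-membered ring this is the most economical of the four plans, and its control of C5 is of comparable quality to the chosen one.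
- Against it: A5 has no oxygen at C1 (a bis-allylic methylene to be oxidised) and carries C6 and C7 as unsubstituted sp2 carbons. The arm must then be added at C6 by conjugate addition next to the quaternary centre, where methyl and the homoprenyl chain offer little facial bias, and the two enone arms must be told apart. C7 still needs the three-carbon ketone unit, and the trisubstituted chain alkene needs the same uncontrolled oxygenation as in Alternative 2.
- Comparison: better on ring-forming economy, weaker on the C5–C6 relationship, which the chosen plan obtains from a single suprafacial event.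

Key step: step 8

Assumption (step 5): the (R)-oxazaborolidinium catalyst is taken to shield the Re face of C-α of the s-trans enal 6, as the accepted formyl C–H···O binding model predicts; the (S)-catalyst would be used, with no other change, if the preference were the reverse on this substrate.

Assumption (step 17): the (S)-sulfonamide ligand is taken to direct the alkenylchromium reagent to the Si face of aldehyde 30; its enantiomer is the remedy if the sense is the opposite.

## Route

Step 1
Reactants: 1 propane-1,3-diol; 2 4-methoxybenzyl chloride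
Product: 3 3-[(4-methoxyphenyl)methoxy]propan-1-ol
Conditions: 1 (3 equiv), NaH (1.0 equiv), THF, 0 °C; then 2, Bu4NI (cat.), 0 °C to rt
Reagents that add atoms: 4-methoxybenzyl chloride (2), COc1ccc(CCl)cc1
Why: Williamson etherification; the excess of the symmetrical diol keeps dialkylation low and the surplus diol is removed by aqueous extraction.

Step 2
Reactants: 3 3-[(4-methoxyphenyl)methoxy]propan-1-ol
Product: 4 3-[(4-methoxyphenyl)methoxy]propanal
Conditions: TEMPO (0.1 equiv), PhI(OAc)2 (1.1 equiv), CH2Cl2, rt
Reagents that add atoms: none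
Why: Oxoammonium (TEMPO) oxidation stops at the aldehyde and is mild enough to avoid β-elimination of the benzylic alkoxide and oxidation of the electron-rich arene.

Step 3
Reactants: 4 3-[(4-methoxyphenyl)methoxy]propanal; 5 2-(triphenyl-λ5-phosphanylidene)propanal
Product: 6 (E)-5-[(4-methoxyphenyl)methoxy]-2-methylpent-2-enal
Conditions: toluene, 80 °C
Reagents that add atoms: 2-(triphenyl-λ5-phosphanylidene)propanal (5), CC(C=O)=P(c1ccccc1)(c1ccccc1)c1ccccc1
Why: Wittig olefination with a stabilised formyl ylide, which should give the (E)-trisubstituted enal under thermodynamic control of the betaine/oxaphosphetane; the less electrophilic product enal does not react further.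

Step 4
Reactants: 7 but-3-en-2-one; 8 triisopropylsilyl trifluoromethanesulfonate
Product: 9 2-(triisopropylsilyloxy)buta-1,3-diene
Conditions: Et3N, Et2O, 0 °C to rt
Reagents that add atoms: triisopropylsilyl trifluoromethanesulfonate (8), CC(C)[Si](C(C)C)(C(C)C)OS(=O)(=O)C(F)(F)F
Why: Soft enolisation and O-silylation of a methyl ketone; the methyl group is the only enolisable position, so the 2-silyloxy diene forms regiospecifically, and the bulky silyl group makes it isolable.

Step 5
Reactants: 6 (E)-5-[(4-methoxyphenyl)methoxy]-2-methylpent-2-enal; 9 2-(triisopropylsilyloxy)buta-1,3-diene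
Product: 10 (1S,6S)-6-{2-[(4-methoxyphenyl)methoxy]ethyl}-1-methyl-4-(triisopropylsilyloxy)cyclohex-3-ene-1-carbaldehyde
Conditions: (R)-1-(2-methylphenyl)-3,3-diphenyltetrahydro-1H,3H-pyrrolo[1,2-c][1,3,2]oxazaborole (0.2 equiv), HN(SO2CF3)2 (0.18 equiv), CH2Cl2, −78 to −40 °C
Reagents that add atoms: 2-(triisopropylsilyloxy)buta-1,3-diene (9), C=CC(=C)O[Si](C(C)C)(C(C)C)C(C)C
Why: Catalytic asymmetric Diels–Alder reaction: the oxazaborolidinium ion binds the formyl oxygen of the s-trans enal, and the nucleophilic CH2 terminus of the enol ether bonds to the β-carbon, so that oxygen ends para to the quaternary carbon. The (E)-geometry is transferred suprafacially (methyl cis to the arm, formyl trans), and the catalyst shields the Re face of C-α, so both stereocentres are set together as (S,S).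

Step 6
Reactants: 10 (1S,6S)-6-{2-[(4-methoxyphenyl)methoxy]ethyl}-1-methyl-4-(triisopropylsilyloxy)cyclohex-3-ene-1-carbaldehyde; 11 (1,3-dioxolan-2-ylmethyl)triphenylphosphonium bromide
Product: 12 2-{2-[(1S,6S)-6-{2-[(4-methoxyphenyl)methoxy]ethyl}-1-methyl-4-(triisopropylsilyloxy)cyclohex-3-en-1-yl]ethenyl}-1,3-dioxolane (Z/E mixture)
Conditions: 11, KOt-Bu, THF, 0 °C to rt
Reagents that add atoms: (1,3-dioxolan-2-ylmethyl)triphenylphosphonium bromide (11), [Br-].C1COC(C[P+](c2ccccc2)(c3ccccc3)c4ccccc4)O1
Why: Wittig olefination with a non-stabilised ylide, which adds readily to the hindered but non-enolisable aldehyde; the alkene geometry is irrelevant because the alkene is reduced next, and the bulky silyl enol ether is stable to the base.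

Step 7
Reactants: 12 2-{2-[(1S,6S)-6-{2-[(4-methoxyphenyl)methoxy]ethyl}-1-methyl-4-(triisopropylsilyloxy)cyclohex-3-en-1-yl]ethenyl}-1,3-dioxolane
Product: 13 2-{2-[(1S,6S)-6-{2-[(4-methoxyphenyl)methoxy]ethyl}-1-methyl-4-(triisopropylsilyloxy)cyclohex-3-en-1-yl]ethyl}-1,3-dioxolane
Conditions: H2 (1 atm), RhCl(PPh3)3 (5 mol %), toluene, rt
Reagents that add atoms: none
Why: Homogeneous hydrogenation; RhCl(PPh3)3 should reduce the 1,2-disubstituted alkene far faster than the trisubstituted silyl enol ether and does not hydrogenolyse the benzylic ether, and both alkene isomers converge on 13.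

Step 8
Reactants: 13 2-{2-[(1S,6S)-6-{2-[(4-methoxyphenyl)methoxy]ethyl}-1-methyl-4-(triisopropylsilyloxy)cyclohex-3-en-1-yl]ethyl}-1,3-dioxolane; 14 bromoform
Product: 16 (5S,6S)-2-bromo-5-[2-(1,3-dioxolan-2-yl)ethyl]-6-{2-[(4-methoxyphenyl)methoxy]ethyl}-5-methylcyclohept-2-en-1-one, via siloxy-dibromocyclopropane 15 (not isolated)
Conditions: 14 (2 equiv), KOt-Bu (2.5 equiv), hexane, −20 °C to rt; filter; then 2,6-lutidine, toluene, 90 °C
Reagents that add atoms: bromoform (14), BrC(Br)Br
Why: Deprotonation of 14 by tert-butoxide and loss of bromide give dibromocarbene, an electrophilic singlet carbene that adds in a concerted (2+1) fashion to the only electron-rich alkene of 13, the C1=C3 silyl enol ether, forming C1–C2 and C2–C3 in the cyclopropane 15. On warming, the C–Br bond cis to the six-membered ring ionises while the C1–C3 bond breaks in a disrotatory two-electron electrocyclic opening assisted by the oxygen lone pair, and the oxygen-stabilised allyl cation over C1–C2–C3 loses its silyl group to bromide to give the 2-bromoenone 16. The closest known reaction type is the dihalocarbene ring expansion of cyclic silyl enol ethers to 2-halocycloalk-2-enones. The seven-membered ring is thus closed by (2+1) cycloaddition followed by one-carbon expansion of the fused bicyclo[4.1.0] system, not by an end-to-end cyclisation. No stereocentre is created: the two ring-fusion centres of 15 vanish in the opening, both faces of the enol ether lead to 16, and C5 and C6 are untouched. Only site selectivity is needed, and the regiodefined enol ether from step 5 fixes where C2 enters, while the anisyl ring, the acetal and the saturated chain are inert to the carbene and offer tert-butoxide no acyl group. The bulky silyl group should keep 15 intact at low temperature, so that the base is removed before the enone is unveiled.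

Step 9
Reactants: 16 (5S,6S)-2-bromo-5-[2-(1,3-dioxolan-2-yl)ethyl]-6-{2-[(4-methoxyphenyl)methoxy]ethyl}-5-methylcyclohept-2-en-1-one; 17 (tributylstannyl)methanol
Product: 18 (5S,6S)-5-[2-(1,3-dioxolan-2-yl)ethyl]-2-(hydroxymethyl)-6-{2-[(4-methoxyphenyl)methoxy]ethyl}-5-methylcyclohept-2-en-1-one
Conditions: 17 (1.5 equiv), Pd(PPh3)4 (10 mol %), 1,4-dioxane, 100 °C
Reagents that add atoms: (tributylstannyl)methanol (17), CCCC[Sn](CCCC)(CCCC)CO
Why: Stille coupling: zerovalent palladium inserts into the C2–Br bond of the bromoenone, the hydroxymethyl group is transferred from tin in preference to butyl, and reductive elimination forms the C2–CH2OH bond. The neutral conditions spare the acetal, the ether and the enolisable ketone.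

Step 10
Reactants: 18 (5S,6S)-5-[2-(1,3-dioxolan-2-yl)ethyl]-2-(hydroxymethyl)-6-{2-[(4-methoxyphenyl)methoxy]ethyl}-5-methylcyclohept-2-en-1-one; 19 tert-butyl(chloro)diphenylsilane
Product: 20 (5S,6S)-2-{[tert-butyl(diphenyl)silyl]oxymethyl}-5-[2-(1,3-dioxolan-2-yl)ethyl]-6-{2-[(4-methoxyphenyl)methoxy]ethyl}-5-methylcyclohept-2-en-1-one
Conditions: 19, imidazole, CH2Cl2, 0 °C to rt
Reagents that add atoms: tert-butyl(chloro)diphenylsilane (19), CC(C)(C)[Si](Cl)(c1ccccc1)c1ccccc1
Why: Silylation of the only hydroxyl group; this silyl ether is chosen because it withstands amide base, the oxidations, dilute aqueous acid and chromium reagents and is still cleaved by fluoride.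

Step 11
Reactants: 20 (5S,6S)-2-{[tert-butyl(diphenyl)silyl]oxymethyl}-5-[2-(1,3-dioxolan-2-yl)ethyl]-6-{2-[(4-methoxyphenyl)methoxy]ethyl}-5-methylcyclohept-2-en-1-one; 21 allyl bromide
Product: 23 (5S,6S,7S)-2-{[tert-butyl(diphenyl)silyl]oxymethyl}-5-[2-(1,3-dioxolan-2-yl)ethyl]-6-{2-[(4-methoxyphenyl)methoxy]ethyl}-5-methyl-7-(prop-2-enyl)cyclohept-2-en-1-one, via lithium enolate 22 (not isolated)
Conditions: LiN(i-Pr)2 (1.1 equiv), THF, −78 °C; then 21, DMPU, −78 to −30 °C
Reagents that add atoms: allyl bromide (21), C=CCBr
Why: Kinetic deprotonation occurs at C7, the only α-carbon bearing hydrogen (the γ-hydrogens at C4 are removed only under equilibrating conditions), and SN2 allylation of the cross-conjugated enolate anti to the adjacent C6 arm should give the 6,7-trans product. C7 stays epimerisable and the trans isomer is also expected to be the more stable, so equilibration can correct a minor cis fraction.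

Step 12
Reactants: 23 (5S,6S,7S)-2-{[tert-butyl(diphenyl)silyl]oxymethyl}-5-[2-(1,3-dioxolan-2-yl)ethyl]-6-{2-[(4-methoxyphenyl)methoxy]ethyl}-5-methyl-7-(prop-2-enyl)cyclohept-2-en-1-one
Product: 24 (5S,6S,7S)-2-{[tert-butyl(diphenyl)silyl]oxymethyl}-5-[2-(1,3-dioxolan-2-yl)ethyl]-6-(2-hydroxyethyl)-5-methyl-7-(prop-2-enyl)cyclohept-2-en-1-one
Conditions: DDQ (1.3 equiv), CH2Cl2–pH 7 phosphate buffer (10:1), 0 °C to rt
Reagents that add atoms: none
Why: Oxidative cleavage of the 4-methoxybenzyl ether by hydride abstraction at the electron-rich benzylic position and hydrolysis of the oxocarbenium ion; the buffer protects the acetal, and the terminal alkene, enone and silyl ether are not oxidised.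

Step 13
Reactants: 24 (5S,6S,7S)-2-{[tert-butyl(diphenyl)silyl]oxymethyl}-5-[2-(1,3-dioxolan-2-yl)ethyl]-6-(2-hydroxyethyl)-5-methyl-7-(prop-2-enyl)cyclohept-2-en-1-one
Product: 25 (5S,6S,7S)-2-{[tert-butyl(diphenyl)silyl]oxymethyl}-5-[2-(1,3-dioxolan-2-yl)ethyl]-5-methyl-6-(2-oxoethyl)-7-(prop-2-enyl)cyclohept-2-en-1-one
Conditions: TEMPO (0.1 equiv), PhI(OAc)2 (1.1 equiv), CH2Cl2, rt
Reagents that add atoms: none
Why: Oxoammonium (TEMPO) oxidation of the only free alcohol to the aldehyde without over-oxidation; the aldehyde is used at once because it is the enolisable partner of the next step.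

Step 14
Reactants: 26 3-methylbut-2-enoic acid (two molecules)
Product: 27 3-methylbut-2-enoic anhydride
Conditions: 26 (2 equiv), DCC (1 equiv), CH2Cl2, 0 °C to rt; filter
Reagents that add atoms: 3-methylbut-2-enoic acid (26, the second molecule), CC(C)=CC(=O)O
Why: Carbodiimide-mediated dehydration: one molecule of 26 adds to DCC to give the O-acylisourea, which acylates the carboxylate of a second molecule of 26, so the anhydride forms from two acid molecules and the water ends in the urea. The anhydride is preferred to the acid chloride, which forms a vinylketene with tertiary amines and gives deconjugated esters.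

Step 15
Reactants: 25 (5S,6S,7S)-2-{[tert-butyl(diphenyl)silyl]oxymethyl}-5-[2-(1,3-dioxolan-2-yl)ethyl]-5-methyl-6-(2-oxoethyl)-7-(prop-2-enyl)cyclohept-2-en-1-one; 27 3-methylbut-2-enoic anhydride
Product: 28 (5S,6S,7S)-2-{[tert-butyl(diphenyl)silyl]oxymethyl}-5-[2-(1,3-dioxolan-2-yl)ethyl]-5-methyl-6-[(E)-2-(3-methylbut-2-enoyloxy)ethenyl]-7-(prop-2-enyl)cyclohept-2-en-1-one
Conditions: 27 (2 equiv), Et3N (3 equiv), DMAP (0.3 equiv), THF, 40 °C
Reagents that add atoms: 3-methylbut-2-enoic anhydride (27), CC(C)=CC(=O)OC(=O)C=C(C)C
Why: O-Acylation of an aldehyde enolate: the amine enolises only the aldehyde, and the acylpyridinium ion from 27 captures it on oxygen. The (E)-isomer should dominate because the bulky ring carbon C6 avoids the cis relationship to the acyloxy group, and the geometric isomers are separable. The 2-oxopropyl group is still an allyl group, so no aldol partner is present.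

Step 16
Reactants: 28 (5S,6S,7S)-2-{[tert-butyl(diphenyl)silyl]oxymethyl}-5-[2-(1,3-dioxolan-2-yl)ethyl]-5-methyl-6-[(E)-2-(3-methylbut-2-enoyloxy)ethenyl]-7-(prop-2-enyl)cyclohept-2-en-1-one
Product: 30 (5S,6S,7S)-2-{[tert-butyl(diphenyl)silyl]oxymethyl}-5-methyl-6-[(E)-2-(3-methylbut-2-enoyloxy)ethenyl]-5-(3-oxopropyl)-7-(2-oxopropyl)cyclohept-2-en-1-one, via methyl ketone acetal 29 (not isolated)
Conditions: PdCl2 (10 mol %), Cu(OAc)2 (20 mol %), O2 (1 atm), DMA–H2O (7:1), rt; then N2, 1 M HCl, rt
Reagents that add atoms: water, O
Why: Tsuji–Wacker oxidation: divalent palladium binds the only monosubstituted alkene, water attacks its internal carbon and β-hydride elimination gives the methyl ketone, while the conjugated, enol-ester and trisubstituted alkenes bind far less well and dioxygen only reoxidises the metals. Acidification then hydrolyses the dioxolane to the aldehyde; the enol ester and the silyl ether should survive dilute acid at room temperature.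

Step 17
Reactants: 30 (5S,6S,7S)-2-{[tert-butyl(diphenyl)silyl]oxymethyl}-5-methyl-6-[(E)-2-(3-methylbut-2-enoyloxy)ethenyl]-5-(3-oxopropyl)-7-(2-oxopropyl)cyclohept-2-en-1-one; 31 2-bromopropene
Product: 32 (5S,6S,7S)-2-{[tert-butyl(diphenyl)silyl]oxymethyl}-5-[(3R)-3-hydroxy-4-methylpent-4-enyl]-5-methyl-6-[(E)-2-(3-methylbut-2-enoyloxy)ethenyl]-7-(2-oxopropyl)cyclohept-2-en-1-one
Conditions: CrCl2 (4 equiv), NiCl2 (5 mol %), (S)-N-[2-(4-isopropyl-4,5-dihydro-1,3-oxazol-2-yl)-6-methylphenyl]methanesulfonamide (4.4 equiv), Et3N (4.4 equiv), 31 (3 equiv), THF, rt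
Reagents that add atoms: 2-bromopropene (31), C=C(C)Br
Why: Asymmetric Nozaki–Hiyama–Kishi coupling: zerovalent nickel activates 31 and hands the alkenyl group to chromium, giving a reagent that adds to aldehydes but not to the two ketones, the enone or the esters. The chiral sulfonamide ligand on chromium is the only source of face selectivity at this remote centre and should direct addition to the Si face, giving the (R)-carbinol.

Step 18
Reactants: 32 (5S,6S,7S)-2-{[tert-butyl(diphenyl)silyl]oxymethyl}-5-[(3R)-3-hydroxy-4-methylpent-4-enyl]-5-methyl-6-[(E)-2-(3-methylbut-2-enoyloxy)ethenyl]-7-(2-oxopropyl)cyclohept-2-en-1-one; 33 methanesulfonic anhydride; 34 hydrogen peroxide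
Product: 36 (5S,6S,7S)-2-{[tert-butyl(diphenyl)silyl]oxymethyl}-5-[(3S)-3-hydroperoxy-4-methylpent-4-enyl]-5-methyl-6-[(E)-2-(3-methylbut-2-enoyloxy)ethenyl]-7-(2-oxopropyl)cyclohept-2-en-1-one, via allylic mesylate 35 (not isolated)
Conditions: 33 (1.3 equiv), Et3N (1.5 equiv), CH2Cl2, −78 °C; then 34 (anhydrous, in Et2O, 20 equiv), 2,6-lutidine, −78 to −20 °C
Reagents that add atoms: hydrogen peroxide (34), OO; methanesulfonic anhydride (33), CS(=O)(=O)OS(C)(=O)=O (in intermediate 35 only)
Why: Sulfonylation of the only free hydroxyl group, then nucleophilic substitution of the secondary allylic sulfonate by neutral hydrogen peroxide, a known route to allylic hydroperoxides. In ether at low temperature backside attack should prevail, converting the (R)-sulfonate into the (S)-hydroperoxide. No peroxide anion is present, so the enone is not epoxidised and the enol ester not cleaved, and lutidine takes up the sulfonic acid that would otherwise promote peroxide addition to the ketones.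

Step 19
Reactants: 36 (5S,6S,7S)-2-{[tert-butyl(diphenyl)silyl]oxymethyl}-5-[(3S)-3-hydroperoxy-4-methylpent-4-enyl]-5-methyl-6-[(E)-2-(3-methylbut-2-enoyloxy)ethenyl]-7-(2-oxopropyl)cyclohept-2-en-1-one
Product: 37 (5S,6S,7S)-5-[(3S)-3-hydroperoxy-4-methylpent-4-enyl]-2-(hydroxymethyl)-5-methyl-6-[(E)-2-(3-methylbut-2-enoyloxy)ethenyl]-7-(2-oxopropyl)cyclohept-2-en-1-one
Conditions: HF·pyridine, pyridine, THF, 0 °C to rt
Reagents that add atoms: none
Why: Fluoride-mediated desilylation driven by Si–F bond formation under buffered, weakly acidic conditions; no base or reductant is present, so the hydroperoxide, enol ester, enone and 1,4-diketone should remain intact.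

## Compound list

1 | propane-1,3-diol | OCCCO | starting material
2 | 4-methoxybenzyl chloride | COc1ccc(CCl)cc1 | starting material
3 | 3-[(4-methoxyphenyl)methoxy]propan-1-ol | OCCCOCc1ccc(OC)cc1 | intermediate
4 | 3-[(4-methoxyphenyl)methoxy]propanal | O=CCCOCc1ccc(OC)cc1 | intermediate
5 | 2-(triphenyl-λ5-phosphanylidene)propanal | CC(C=O)=P(c1ccccc1)(c1ccccc1)c1ccccc1 | starting material
6 | (E)-5-[(4-methoxyphenyl)methoxy]-2-methylpent-2-enal | O=C/C(C)=C/CCOCc1ccc(OC)cc1 | intermediate
7 | but-3-en-2-one | C=CC(C)=O | starting material
8 | triisopropylsilyl trifluoromethanesulfonate | CC(C)[Si](C(C)C)(C(C)C)OS(=O)(=O)C(F)(F)F | starting material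
9 | 2-(triisopropylsilyloxy)buta-1,3-diene | C=CC(=C)O[Si](C(C)C)(C(C)C)C(C)C | intermediate
10 | (1S,6S)-6-{2-[(4-methoxyphenyl)methoxy]ethyl}-1-methyl-4-(triisopropylsilyloxy)cyclohex-3-ene-1-carbaldehyde | O=C[C@@]1(C)CC=C(O[Si](C(C)C)(C(C)C)C(C)C)C[C@@H]1CCOCc2ccc(OC)cc2 | intermediate
11 | (1,3-dioxolan-2-ylmethyl)triphenylphosphonium bromide | [Br-].C1COC(C[P+](c2ccccc2)(c3ccccc3)c4ccccc4)O1 | starting material
12 | 2-{2-[(1S,6S)-6-{2-[(4-methoxyphenyl)methoxy]ethyl}-1-methyl-4-(triisopropylsilyloxy)cyclohex-3-en-1-yl]ethenyl}-1,3-dioxolane (Z/E mixture) | C(=C[C@@]1(C)CC=C(O[Si](C(C)C)(C(C)C)C(C)C)C[C@@H]1CCOCc2ccc(OC)cc2)C3OCCO3 | intermediate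
13 | 2-{2-[(1S,6S)-6-{2-[(4-methoxyphenyl)methoxy]ethyl}-1-methyl-4-(triisopropylsilyloxy)cyclohex-3-en-1-yl]ethyl}-1,3-dioxolane | C1COC(CC[C@@]2(C)CC=C(O[Si](C(C)C)(C(C)C)C(C)C)C[C@@H]2CCOCc3ccc(OC)cc3)O1 | intermediate
14 | bromoform | BrC(Br)Br | starting material
15 | 7,7-dibromo-1-(triisopropylsilyloxy)bicyclo[4.1.0]heptane adduct of 13 (both cis-fused ring-fusion isomers; C5 and C6 as in 13) | C1COC(CC[C@@]2(C)CC3C(Br)(Br)C3(O[Si](C(C)C)(C(C)C)C(C)C)C[C@@H]2CCOCc4ccc(OC)cc4)O1 | intermediate (not isolated)
16 | (5S,6S)-2-bromo-5-[2-(1,3-dioxolan-2-yl)ethyl]-6-{2-[(4-methoxyphenyl)methoxy]ethyl}-5-methylcyclohept-2-en-1-one | C1COC(CC[C@@]2(C)CC=C(Br)C(=O)C[C@@H]2CCOCc3ccc(OC)cc3)O1 | intermediate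
17 | (tributylstannyl)methanol | CCCC[Sn](CCCC)(CCCC)CO | starting material
18 | (5S,6S)-5-[2-(1,3-dioxolan-2-yl)ethyl]-2-(hydroxymethyl)-6-{2-[(4-methoxyphenyl)methoxy]ethyl}-5-methylcyclohept-2-en-1-one | C1COC(CC[C@@]2(C)CC=C(CO)C(=O)C[C@@H]2CCOCc3ccc(OC)cc3)O1 | intermediate
19 | tert-butyl(chloro)diphenylsilane | CC(C)(C)[Si](Cl)(c1ccccc1)c1ccccc1 | starting material
20 | (5S,6S)-2-{[tert-butyl(diphenyl)silyl]oxymethyl}-5-[2-(1,3-dioxolan-2-yl)ethyl]-6-{2-[(4-methoxyphenyl)methoxy]ethyl}-5-methylcyclohept-2-en-1-one | C1COC(CC[C@@]2(C)CC=C(CO[Si](c3ccccc3)(c4ccccc4)C(C)(C)C)C(=O)C[C@@H]2CCOCc5ccc(OC)cc5)O1 | intermediate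
21 | allyl bromide | C=CCBr | starting material
22 | lithium C1(O)=C7 enolate of 20 | C1COC(CC[C@@]2(C)CC=C(CO[Si](c3ccccc3)(c4ccccc4)C(C)(C)C)C(O[Li])=C[C@@H]2CCOCc5ccc(OC)cc5)O1 | intermediate (not isolated)
23 | (5S,6S,7S)-2-{[tert-butyl(diphenyl)silyl]oxymethyl}-5-[2-(1,3-dioxolan-2-yl)ethyl]-6-{2-[(4-methoxyphenyl)methoxy]ethyl}-5-methyl-7-(prop-2-enyl)cyclohept-2-en-1-one | C1COC(CC[C@@]2(C)CC=C(CO[Si](c3ccccc3)(c4ccccc4)C(C)(C)C)C(=O)[C@@H](CC=C)[C@@H]2CCOCc5ccc(OC)cc5)O1 | intermediate
24 | (5S,6S,7S)-2-{[tert-butyl(diphenyl)silyl]oxymethyl}-5-[2-(1,3-dioxolan-2-yl)ethyl]-6-(2-hydroxyethyl)-5-methyl-7-(prop-2-enyl)cyclohept-2-en-1-one | C1COC(CC[C@@]2(C)CC=C(CO[Si](c3ccccc3)(c4ccccc4)C(C)(C)C)C(=O)[C@@H](CC=C)[C@@H]2CCO)O1 | intermediate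
25 | (5S,6S,7S)-2-{[tert-butyl(diphenyl)silyl]oxymethyl}-5-[2-(1,3-dioxolan-2-yl)ethyl]-5-methyl-6-(2-oxoethyl)-7-(prop-2-enyl)cyclohept-2-en-1-one | C1COC(CC[C@@]2(C)CC=C(CO[Si](c3ccccc3)(c4ccccc4)C(C)(C)C)C(=O)[C@@H](CC=C)[C@@H]2CC=O)O1 | intermediate
26 | 3-methylbut-2-enoic acid | CC(C)=CC(=O)O | starting material
27 | 3-methylbut-2-enoic anhydride | CC(C)=CC(=O)OC(=O)C=C(C)C | intermediate
28 | (5S,6S,7S)-2-{[tert-butyl(diphenyl)silyl]oxymethyl}-5-[2-(1,3-dioxolan-2-yl)ethyl]-5-methyl-6-[(E)-2-(3-methylbut-2-enoyloxy)ethenyl]-7-(prop-2-enyl)cyclohept-2-en-1-one | C1COC(CC[C@@]2(C)CC=C(CO[Si](c3ccccc3)(c4ccccc4)C(C)(C)C)C(=O)[C@@H](CC=C)[C@@H]2/C=C/OC(=O)C=C(C)C)O1 | intermediate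
29 | (5S,6S,7S)-2-{[tert-butyl(diphenyl)silyl]oxymethyl}-5-[2-(1,3-dioxolan-2-yl)ethyl]-5-methyl-6-[(E)-2-(3-methylbut-2-enoyloxy)ethenyl]-7-(2-oxopropyl)cyclohept-2-en-1-one | C1COC(CC[C@@]2(C)CC=C(CO[Si](c3ccccc3)(c4ccccc4)C(C)(C)C)C(=O)[C@@H](CC(C)=O)[C@@H]2/C=C/OC(=O)C=C(C)C)O1 | intermediate (not isolated)
30 | (5S,6S,7S)-2-{[tert-butyl(diphenyl)silyl]oxymethyl}-5-methyl-6-[(E)-2-(3-methylbut-2-enoyloxy)ethenyl]-5-(3-oxopropyl)-7-(2-oxopropyl)cyclohept-2-en-1-one | O=CCC[C@@]1(C)CC=C(CO[Si](c2ccccc2)(c3ccccc3)C(C)(C)C)C(=O)[C@@H](CC(C)=O)[C@@H]1/C=C/OC(=O)C=C(C)C | intermediate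
31 | 2-bromopropene | C=C(C)Br | starting material
32 | (5S,6S,7S)-2-{[tert-butyl(diphenyl)silyl]oxymethyl}-5-[(3R)-3-hydroxy-4-methylpent-4-enyl]-5-methyl-6-[(E)-2-(3-methylbut-2-enoyloxy)ethenyl]-7-(2-oxopropyl)cyclohept-2-en-1-one | C=C(C)[C@@H](CC[C@@]1(C)CC=C(CO[Si](c2ccccc2)(c3ccccc3)C(C)(C)C)C(=O)[C@@H](CC(C)=O)[C@@H]1/C=C/OC(=O)C=C(C)C)O | intermediate
33 | methanesulfonic anhydride | CS(=O)(=O)OS(C)(=O)=O | starting material
34 | hydrogen peroxide | OO | starting material
35 | (3R)-methanesulfonate of 32 | C=C(C)[C@@H](CC[C@@]1(C)CC=C(CO[Si](c2ccccc2)(c3ccccc3)C(C)(C)C)C(=O)[C@@H](CC(C)=O)[C@@H]1/C=C/OC(=O)C=C(C)C)OS(C)(=O)=O | intermediate (not isolated)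
36 | (5S,6S,7S)-2-{[tert-butyl(diphenyl)silyl]oxymethyl}-5-[(3S)-3-hydroperoxy-4-methylpent-4-enyl]-5-methyl-6-[(E)-2-(3-methylbut-2-enoyloxy)ethenyl]-7-(2-oxopropyl)cyclohept-2-en-1-one | C=C(C)[C@H](CC[C@@]1(C)CC=C(CO[Si](c2ccccc2)(c3ccccc3)C(C)(C)C)C(=O)[C@@H](CC(C)=O)[C@@H]1/C=C/OC(=O)C=C(C)C)OO | intermediate
37 | (5S,6S,7S)-5-[(3S)-3-hydroperoxy-4-methylpent-4-enyl]-2-(hydroxymethyl)-5-methyl-6-[(E)-2-(3-methylbut-2-enoyloxy)ethenyl]-7-(2-oxopropyl)cyclohept-2-en-1-one | C=C(C)[C@H](CC[C@@]1(C)CC=C(CO)C(=O)[C@@H](CC(C)=O)[C@@H]1/C=C/OC(=O)C=C(C)C)OO | target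

## Step count and least certain steps

Total step count: 19. Longest linear sequence: 17 steps (steps 1–3, 5–13 and 15–19); steps 4 and 14 are one-step side branches.

**Step 8 (key step).** The most likely failure is in the opening of 15, not in the carbene addition. If the silyl group is lost before ionisation, the cyclopropanolate can cleave toward the dibromomethyl carbon and give a non-expanded ketone. The silyl bromide released on heating may also attack the acetal.
Fallback: setting out from 13, cyclopropanation with Et2Zn/CH2I2 gives the siloxycyclopropane F1. Oxidative opening of its ring-fusion bond with FeCl3 in DMF gives the ring-enlarged 3-chloro ketone F2. Elimination with NaOAc in methanol gives the cyclohept-2-enone F3, and iodination at C2 with I2/pyridine gives the 2-iodoenone F4. F4 is coupled with 17 under the conditions of step 9 and the route is rejoined at 18.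

**Step 18.** The allylic mesylate may ionise before it is substituted, which would erode the configuration, and the peroxide may attack the alkene terminus with allylic transposition. Acid-promoted addition of the peroxide to the methyl ketone is a further drain.
Fallback: setting out from 30, Wittig olefination at −78 °C with the ylide from isopropyltriphenylphosphonium iodide (aldehyde-selective) gives the trisubstituted alkene F5. Dye-sensitised photooxygenation (O2, tetraphenylporphyrin, visible light, CH2Cl2, 0 °C; Schenck ene reaction) then gives 36 together with its carbinol epimer F6 and the tertiary regioisomer F7, and 36 is isolated by preparative HPLC and re-enters the route before step 19. This gives up control at the carbinol carbon and relies on separation.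

**Step 15.** Poor geometric selectivity in the enolisation/acylation is the main risk, since enol esters of aldehydes often form as E/Z mixtures; partial epimerisation at C7 under the amine is a second one.
Fallback: setting out from 25, aldehyde-selective silylation (t-BuMe2SiCl, DBU, CH2Cl2) gives the (E)-silyl enol ether F8 and its (Z)-isomer F9, which are separated; F9 is hydrolysed back to 25 and recycled. F8 is acylated with retention of geometry by 3-methylbut-2-enoyl fluoride F10 (from the commercial acid chloride and KF) under catalysis by Bu4N[Ph3SiF2] in THF, returning to the route at 28.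

**Step 17.** Insufficient face selectivity is the main risk, because the aldehyde is unbranched and remote from all stereocentres and the ligand must do all the work; homocoupling of the alkenyl halide on nickel is the second.
Fallback: setting out from 30, the ligand-free coupling (CrCl2, NiCl2 cat., DMF) gives 32 together with its (3S)-epimer F11. Kinetic resolution by titanium–tartrate epoxidation (Ti(Oi-Pr)4, L-(+)-diisopropyl tartrate, t-BuOOH, 4 Å sieves, CH2Cl2, −20 °C) should convert F11, the fast-reacting carbinol configuration for this tartrate, into the epoxy alcohol F12 and leave 32, at which the route is rejoined; at most half of the material is kept.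

**Step 5.** The trisubstituted enal is a sluggish dienophile at the low temperature that selectivity requires, so that protodesilylation or oligomerisation of the acid-sensitive diene by the strong Lewis acid may outrun the cycloaddition, and raising the temperature erodes facial selectivity.
Fallback: setting out from 6 and 9, the cycloaddition promoted by Me2AlCl (CH2Cl2, −78 °C) gives 10 together with its enantiomer F13, and 10 is obtained by preparative chromatography on a chiral stationary phase, returning to the route at 10.

## Further compounds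

F1 | step 8 | 1-(triisopropylsilyloxy)bicyclo[4.1.0]heptane analogue of 13 (both ring-fusion isomers) | C1COC(CC[C@@]2(C)CC3CC3(O[Si](C(C)C)(C(C)C)C(C)C)C[C@@H]2CCOCc4ccc(OC)cc4)O1
F2 | step 8 | (5S,6S)-3-chloro-5-[2-(1,3-dioxolan-2-yl)ethyl]-6-{2-[(4-methoxyphenyl)methoxy]ethyl}-5-methylcycloheptan-1-one (C3 epimers) | C1COC(CC[C@@]2(C)CC(Cl)CC(=O)C[C@@H]2CCOCc3ccc(OC)cc3)O1
F3 | step 8 | (5S,6S)-5-[2-(1,3-dioxolan-2-yl)ethyl]-6-{2-[(4-methoxyphenyl)methoxy]ethyl}-5-methylcyclohept-2-en-1-one | C1COC(CC[C@@]2(C)CC=CC(=O)C[C@@H]2CCOCc3ccc(OC)cc3)O1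
F4 | step 8 | (5S,6S)-5-[2-(1,3-dioxolan-2-yl)ethyl]-2-iodo-6-{2-[(4-methoxyphenyl)methoxy]ethyl}-5-methylcyclohept-2-en-1-one | C1COC(CC[C@@]2(C)CC=C(I)C(=O)C[C@@H]2CCOCc3ccc(OC)cc3)O1
F5 | step 18 | (5S,6S,7S)-2-{[tert-butyl(diphenyl)silyl]oxymethyl}-5-methyl-6-[(E)-2-(3-methylbut-2-enoyloxy)ethenyl]-5-(4-methylpent-3-enyl)-7-(2-oxopropyl)cyclohept-2-en-1-one | CC(C)=CCC[C@@]1(C)CC=C(CO[Si](c2ccccc2)(c3ccccc3)C(C)(C)C)C(=O)[C@@H](CC(C)=O)[C@@H]1/C=C/OC(=O)C=C(C)C
F6 | step 18 | (3R)-hydroperoxide epimer of 36 | C=C(C)[C@@H](CC[C@@]1(C)CC=C(CO[Si](c2ccccc2)(c3ccccc3)C(C)(C)C)C(=O)[C@@H](CC(C)=O)[C@@H]1/C=C/OC(=O)C=C(C)C)OO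
F7 | step 18 | tertiary regioisomer of 36 with an (E)-4-hydroperoxy-4-methylpent-2-enyl chain | CC(C)(OO)/C=C/C[C@@]1(C)CC=C(CO[Si](c2ccccc2)(c3ccccc3)C(C)(C)C)C(=O)[C@@H](CC(C)=O)[C@@H]1/C=C/OC(=O)C=C(C)C
F8 | step 15 | (E)-tert-butyldimethylsilyl enol ether of 25 | C1COC(CC[C@@]2(C)CC=C(CO[Si](c3ccccc3)(c4ccccc4)C(C)(C)C)C(=O)[C@@H](CC=C)[C@@H]2/C=C/O[Si](C)(C)C(C)(C)C)O1
F9 | step 15 | (Z)-tert-butyldimethylsilyl enol ether of 25 | C1COC(CC[C@@]2(C)CC=C(CO[Si](c3ccccc3)(c4ccccc4)C(C)(C)C)C(=O)[C@@H](CC=C)[C@@H]2/C=C\O[Si](C)(C)C(C)(C)C)O1
F10 | step 15 | 3-methylbut-2-enoyl fluoride | CC(C)=CC(F)=O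
F11 | step 17 | (3S)-carbinol epimer of 32 | C=C(C)[C@H](CC[C@@]1(C)CC=C(CO[Si](c2ccccc2)(c3ccccc3)C(C)(C)C)C(=O)[C@@H](CC(C)=O)[C@@H]1/C=C/OC(=O)C=C(C)C)O
F12 | step 17 | epoxy alcohol from F11 (epoxide of the isopropenyl group, carbinol S) | CC1(CO1)[C@H](CC[C@@]2(C)CC=C(CO[Si](c3ccccc3)(c4ccccc4)C(C)(C)C)C(=O)[C@@H](CC(C)=O)[C@@H]2/C=C/OC(=O)C=C(C)C)O
F13 | step 5 | (1R,6R)-enantiomer of 10 | O=C[C@]1(C)CC=C(O[Si](C(C)C)(C(C)C)C(C)C)C[C@H]1CCOCc2ccc(OC)cc2
A1 | alternative 1 | cis-fused bicyclo[5.4.0]undecenone trimethylsilyl enol ether bearing the allyl/methyl quaternary carbon | C=CC[C@@]1(C)CCCC(=O)[C@@H]2CC(C)=C(O[Si](C)(C)C)C[C@H]12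
A2 | alternative 1 | (R)-4-allyl-4-methylcyclohept-2-en-1-one | C=CC[C@@]1(C)CCCC(=O)C=C1
A3 | alternative 1 | 2-methyl-3-(trimethylsilyloxy)buta-1,3-diene | C=C(C)C(=C)O[Si](C)(C)C
A4 | alternative 2 | cyclohepta[b]furan with the C2=C3 alkene, silyloxymethyl group, homoprenyl chain and dioxolanylmethyl arm | CC(C)=CCC[C@@]1(C)CC=C(CO[Si](C)(C)C(C)(C)C)c2oc(C)cc2[C@@H]1CC3OCCO3
A5 | alternative 3 | methyl cyclohepta-1,4-dienecarboxylate with quaternary C5 | CC(C)=CCC[C@@]1(C)CC=C(C(=O)OC)CC=C1
A6 | alternative 3 | (E)-4,8-dimethylnona-1,3,7-triene | C=C/C=C(\C)CCC=C(C)C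
A7 | alternative 3 | methyl 2-diazobut-3-enoate | C=CC(=[N+]=[N-])C(=O)OC
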